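The target in the grey flask reads 15.6% at 0.667 min and 13.8% at 4.00 min. The amber flask, charged with more partner, reads 23.2% at 4.00 min.

| setting | grey | amber | flask |
|---|---|---|---|
| starting material | 1 mM | 1 mM | 1.0 mM |
| partner | 2 mM | 3 mM | 2.00 mM |
| second substrate | 1 mM | 1 mM | 1.00 mM |
| temperature | 5 °C | 5 °C | 5 °C |
| remark | the very flask that is asked about, followed so far | run made earlier |  |
| time |  |  | 5.0 min |

- grey (time / min: target / %): 0.667: 15.6; 1.33: 14.9; 2.00: 14.0; 2.50: 14.2; 3.00: 13.3; 4.00: 13.8
- amber (time / min: target / %): 0.250: 18.4; 0.667: 23.7; 1.33: 23.9; 2.00: 23.1; 2.50: 24.0; 4.00: 23.2

(standard deviation of a reading: 0.3 percentage points)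

- what is taken out of target is counted as made
- what was read earlier has a scatter of 0.3 percentage points, one standard deviation
- additions bring no volume worth counting
- the earlier runs do not show what temperature does; that part of a forecast is a guess

- south-east: at 5.0 min raise the temperature by 25 K, then wait 10 min
- east: change nothing and wait 10 min more
- south-west: at 5.0 min add partner, 50.0% of the amount charged, then wait 10 min
- west: at 5.0 min take out 90% of the target then present, then wait 10 min

- target, in percent of the starting material first charged, at 5.0 min
- the option that brings most further target ("none" if no option brings more than 2 percentage points) (south-east / east / south-west / west / none)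
- target present, with what was taken out counted in, in percent of the starting material first charged, after south-east
- target present, with what was taken out counted in, in percent of the starting material first charged, after west

*What stands in the grey flask at 5.0 min?* The target falls from its first reading, but from 2.00 min on it is flat within the scatter. Those later readings average 13.8%, and I commit to that. The amber readings from 1.33 min on average 23.5%.

*Is this a balance of starting material and partner, as charged?* Test it with the quotient of target over starting material times partner, each of these two reckoned as its charge minus the target. The grey flask reads 0.0862 mM⁻¹ and the amber flask 0.111 mM⁻¹. They differ by a factor of 1.29, so the charged partner looks like the wrong concentration.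

*Which concentration, then?* My guess is that second substrate takes partner one for one. Define the partner excess E as 1.00 mM in the grey flask, charged partner minus charged second substrate, and 2.00 mM in the amber flask. With E in place of the charge, the quotients read 0.186 mM⁻¹ and 0.175 mM⁻¹, a factor of 1.06 apart.

*But both flasks charge 1 mM of second substrate. Is that proof?* No. It is a better fit, not a demonstration.

*What do you expect?* South-west lifts E to 2.00 mM, the amber value, so I expect a gain of 9.7 percentage points. Waiting should give nothing on a flat line. Warming remains a guess.

The forecast gives 13.7% now, west as best, 11% after south-east and 23% after west. On warming it reasons “association is probably exothermic, so the target falls”.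

    starting material + second substrate → cross product (k = 14.0 M⁻¹ s⁻¹, Ea = 38.0 kJ mol⁻¹)
    second substrate + partner → second product (k = 20.0 M⁻¹ s⁻¹, Ea = 38.0 kJ mol⁻¹)
    starting material + partner ⇌ target (K = 290 M⁻¹, k = 8.50 M⁻¹ s⁻¹, Ea = 39.0 kJ mol⁻¹, ΔH = 17.0 kJ mol⁻¹)
    starting material ⇌ dormant form (K = 0.480, k = 0.0330 s⁻¹, Ea = 65.0 kJ mol⁻¹, ΔH = −66.0 kJ mol⁻¹)
    (constants at 5 °C)

The flask gives 13.7% now, and south-east is best, gaining 12 points and reaching 25.7%. West reaches 23.0%. A repeat held at 30 °C from the start has 2.18% in the dormant form at 5.00 min, against 20.9% in the grey flask at that time. South-east leaves E at 1.00 mM, so E prices no gain there. E does price south-west: it promised 9.7 points, and the flask gives 8.3 points.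

In the neighbour charged with 4.0 mM of second substrate, other charges as in the recipe, E is −2.00 mM. That is negative, so I expect hardly any target there, with partner as the limiting reagent. That neighbour gives 0.00820% target, hardly any, with 0.074% of its partner and 26% of its second substrate left.

(The numbers in the tables were generated by integration with constants of no real substance; the scatter is artificial.)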